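**Assumption:** larreantin has no stereocentre and its biaryl axis rotates freely, so it is achiral and there is no enantiomer to select; the route makes the one constitution given.

## Retrosynthetic overview

1. Larreantin 20 ⇐ quinone diacetate 19 ⇐ 1,2,4-trimethoxynaphthalene 18; ring A is carried as a trimethoxyarene and the quinone is unveiled by oxidative demethylation at the end.
2. The C6 benzyl group ⇐ naphthaldehyde 12 + arylmagnesium bromide 14, then ionic deoxygenation.
3. The C8 aryl group ⇐ naphthyl triflate 8 + boronic acid 9 (Suzuki coupling).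
4. The naphthalene core ⇐ Stobbe condensation of 2,4,5-trimethoxybenzaldehyde 1 with dimethyl methylsuccinate 2. This intermolecular aldol C–C bond formation is the key fragment union; it is followed by Friedel–Crafts cycloacylation.
5. Ring order: ring A (future quinone) is bought with 1; ring B (carrying H, ester, methyl, oxygen) is closed in step 2; no further ring is formed.

Numbering note: compounds 6–15 are named as 2-naphthoates (ester carbon = C2). From 16 on the target numbering is used (old C2, C3, C4, C5, C6, C8 = new C6, C7, C8, C1, C2, C4).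

## Route

**Step 1**
Reactants: 1 2,4,5-trimethoxybenzaldehyde; 2 dimethyl 2-methylbutanedioate (dimethyl methylsuccinate, racemic)
Product: 4 (E)-3-(methoxycarbonyl)-2-methyl-4-(2,4,5-trimethoxyphenyl)but-3-enoic acid (racemic), via paraconic ester lactone 3 (not isolated)
Conditions: KOtBu (1.5 equiv), tBuOH, reflux; then aq. HCl, acid–base extraction
Reagents that add atoms: none
Why: Stobbe condensation, in which the methylene enolate of 2 adds to the non-enolisable aldehyde in an intermolecular aldol reaction, the alkoxide lactonises onto the distal ester, and E1cB opening of the lactone (possible only when the attacking carbon still bears a hydrogen, which places the methyl on the acid-bearing carbon) gives the (E)-half-ester; the stereocentre inherited from racemic 2 is erased in step 2.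

**Step 2**
Reactants: 4 (E)-3-(methoxycarbonyl)-2-methyl-4-(2,4,5-trimethoxyphenyl)but-3-enoic acid
Product: 7 methyl 4-(acetyloxy)-5,6,8-trimethoxy-3-methyl-2-naphthoate, via mixed acetic anhydride 5 (not isolated), via free naphthol 6 (not isolated)
Conditions: Ac2O, NaOAc, reflux (140 °C), 3 h
Reagents that add atoms: acetic anhydride, CC(=O)OC(C)=O
Why: Mixed-anhydride activation, then intramolecular Friedel–Crafts acylation at the only free ortho position of ring A (ortho to a methoxy group), enolisation to the naphthol and O-acetylation, which is the standard Stobbe benzannulation.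

**Step 3**
Reactants: 7 methyl 4-(acetyloxy)-5,6,8-trimethoxy-3-methyl-2-naphthoate
Product: 6 methyl 4-hydroxy-5,6,8-trimethoxy-3-methyl-2-naphthoate (the naphthol passed through in step 2, now isolated)
Conditions: K2CO3 (0.5 equiv), MeOH, argon, rt; then dilute aq. HCl
Reagents that add atoms: none
Why: Base-catalysed transesterification cleaves the aryl acetate far faster than the hindered conjugated methyl ester, whose exchange with methanol is degenerate anyway.

**Step 4**
Reactants: 6 methyl 4-hydroxy-5,6,8-trimethoxy-3-methyl-2-naphthoate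
Product: 8 methyl 5,6,8-trimethoxy-3-methyl-4-{[(trifluoromethyl)sulfonyl]oxy}-2-naphthoate
Conditions: Tf2O, pyridine, CH2Cl2, 0 °C
Reagents that add atoms: trifluoromethanesulfonic anhydride, O=S(=O)(OS(=O)(=O)C(F)(F)F)C(F)(F)F
Why: O-sulfonylation of the naphthol with pyridine as acid scavenger, so the electron-rich ring A is not attacked.

**Step 5**
Reactants: 8 naphthyl triflate; 9 [4-(benzyloxy)-3-methoxyphenyl]boronic acid
Product: 10 methyl 4-[4-(benzyloxy)-3-methoxyphenyl]-5,6,8-trimethoxy-3-methyl-2-naphthoate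
Conditions: Pd(OAc)2 (5 mol %), SPhos (10 mol %), K3PO4 (3 equiv), toluene/H2O 10:1, 100 °C
Reagents that add atoms: none
Why: Suzuki–Miyaura coupling, in which the bulky electron-rich biarylphosphine lets zerovalent palladium insert into the di-ortho-substituted triflate while the unhindered boronic acid transmetalates readily.

**Step 6**
Reactants: 10 methyl 4-[4-(benzyloxy)-3-methoxyphenyl]-5,6,8-trimethoxy-3-methyl-2-naphthoate
Product: 11 {4-[4-(benzyloxy)-3-methoxyphenyl]-5,6,8-trimethoxy-3-methylnaphthalen-2-yl}methanol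
Conditions: LiAlH4, THF, 0 °C to rt; then H2O
Reagents that add atoms: none
Why: Hydride reduction of the aryl ester to the benzylic alcohol; aryl ethers and the benzyl ether are inert.

**Step 7**
Reactants: 11 naphthylmethanol
Product: 12 4-[4-(benzyloxy)-3-methoxyphenyl]-5,6,8-trimethoxy-3-methyl-2-naphthaldehyde
Conditions: Dess–Martin periodinane (1.2 equiv), CH2Cl2, 0 °C to rt
Reagents that add atoms: none
Why: Dess–Martin oxidation stops cleanly at the aldehyde and does not touch the electron-rich arenes.

**Step 8**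
Reactants: 12 naphthaldehyde; 13 1-(benzyloxy)-4-bromo-2-methoxybenzene
Product: 15 [4-(benzyloxy)-3-methoxyphenyl]{4-[4-(benzyloxy)-3-methoxyphenyl]-5,6,8-trimethoxy-3-methylnaphthalen-2-yl}methanol (racemic), via arylmagnesium bromide 14 (not isolated)
Conditions: 13, Mg turnings, THF, reflux; then 12, THF, 0 °C; sat. aq. NH4Cl
Reagents that add atoms: none
Why: Grignard addition to the aldehyde; the new carbinol stereocentre is formed racemic and is removed in step 9.

**Step 9**
Reactants: 15 diarylmethanol
Product: 16 6-[4-(benzyloxy)-3-methoxybenzyl]-8-[4-(benzyloxy)-3-methoxyphenyl]-1,2,4-trimethoxy-7-methylnaphthalene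
Conditions: Et3SiH (5 equiv), TFA (10 equiv), CH2Cl2, 0 °C
Reagents that add atoms: none
Why: Ionic hydrogenation, in which the doubly benzylic cation stabilised by the para-benzyloxy group is trapped by silane hydride faster than it can alkylate another arene.

**Step 10**
Reactants: 16 bis(benzyl ether)
Product: 17 6-(4-hydroxy-3-methoxybenzyl)-8-(4-hydroxy-3-methoxyphenyl)-1,2,4-trimethoxy-7-methylnaphthalene
Conditions: H2 (1 atm), 10% Pd/C, EtOAc/MeOH, rt
Reagents that add atoms: none
Why: Hydrogenolysis of both O-benzyl groups, done before the quinone exists so nothing else is reducible.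

**Step 11**
Reactants: 17 bisphenol
Product: 18 6-[4-(acetyloxy)-3-methoxybenzyl]-8-[4-(acetyloxy)-3-methoxyphenyl]-1,2,4-trimethoxy-7-methylnaphthalene
Conditions: Ac2O, pyridine, DMAP (cat.), CH2Cl2, rt
Reagents that add atoms: acetic anhydride, CC(=O)OC(C)=O
Why: O-acetylation masks the phenols and deactivates both guaiacyl rings towards the oxidant of step 12.

**Step 12**
Reactants: 18 diacetate
Product: 19 6-[4-(acetyloxy)-3-methoxybenzyl]-8-[4-(acetyloxy)-3-methoxyphenyl]-2-methoxy-7-methylnaphthalene-1,4-dione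
Conditions: (NH4)2Ce(NO3)6 (2.5 equiv), MeCN/H2O 2:1, 0 °C, 20 min
Reagents that add atoms: water, O
Why: Oxidative demethylation by tetravalent cerium, in which the most electron-rich ring is oxidised and its para-related C1 and C4 methoxy groups become the carbonyls (oxygen from water), leaving the C2 methoxy group.

**Step 13**
Reactants: 19 quinone diacetate
Product: 20 larreantin, 6-(4-hydroxy-3-methoxybenzyl)-8-(4-hydroxy-3-methoxyphenyl)-2-methoxy-7-methylnaphthalene-1,4-dione
Conditions: HCl (cat., 1.25 M in MeOH), MeOH/CH2Cl2, rt to 40 °C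
Reagents that add atoms: none
Why: Acid-catalysed transesterification removes both aryl acetates, while the 2-methoxy-1,4-quinone is the thermodynamic product in acidic methanol, so any 4-methoxy-1,2-quinone carried over from step 12 converges on it.

## Compound list

1 | 2,4,5-trimethoxybenzaldehyde | COc1cc(OC)c(OC)cc1C=O | starting material
2 | dimethyl 2-methylbutanedioate (racemic) | COC(=O)CC(C)C(=O)OC | starting material
3 | methyl 4-methyl-5-oxo-2-(2,4,5-trimethoxyphenyl)oxolane-3-carboxylate (paraconic ester, diastereomer mixture, racemic) | COC(=O)C1C(C)C(=O)OC1c1cc(OC)c(OC)cc1OC | intermediate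
4 | (E)-3-(methoxycarbonyl)-2-methyl-4-(2,4,5-trimethoxyphenyl)but-3-enoic acid (racemic) | COC(=O)/C(C(C)C(=O)O)=C/c1cc(OC)c(OC)cc1OC | intermediate
5 | mixed anhydride of 4 with acetic acid | COC(=O)/C(C(C)C(=O)OC(C)=O)=C/c1cc(OC)c(OC)cc1OC | intermediate
6 | methyl 4-hydroxy-5,6,8-trimethoxy-3-methyl-2-naphthoate | COC(=O)c1cc2c(OC)cc(OC)c(OC)c2c(O)c1C | intermediate
7 | methyl 4-(acetyloxy)-5,6,8-trimethoxy-3-methyl-2-naphthoate | COC(=O)c1cc2c(OC)cc(OC)c(OC)c2c(OC(C)=O)c1C | intermediate
8 | methyl 5,6,8-trimethoxy-3-methyl-4-{[(trifluoromethyl)sulfonyl]oxy}-2-naphthoate | COC(=O)c1cc2c(OC)cc(OC)c(OC)c2c(OS(=O)(=O)C(F)(F)F)c1C | intermediate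
9 | [4-(benzyloxy)-3-methoxyphenyl]boronic acid | COc1cc(B(O)O)ccc1OCc1ccccc1 | starting material
10 | methyl 4-[4-(benzyloxy)-3-methoxyphenyl]-5,6,8-trimethoxy-3-methyl-2-naphthoate | COC(=O)c1cc2c(OC)cc(OC)c(OC)c2c(-c3ccc(OCc4ccccc4)c(OC)c3)c1C | intermediate
11 | {4-[4-(benzyloxy)-3-methoxyphenyl]-5,6,8-trimethoxy-3-methylnaphthalen-2-yl}methanol | OCc1cc2c(OC)cc(OC)c(OC)c2c(-c3ccc(OCc4ccccc4)c(OC)c3)c1C | intermediate
12 | 4-[4-(benzyloxy)-3-methoxyphenyl]-5,6,8-trimethoxy-3-methyl-2-naphthaldehyde | O=Cc1cc2c(OC)cc(OC)c(OC)c2c(-c3ccc(OCc4ccccc4)c(OC)c3)c1C | intermediate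
13 | 1-(benzyloxy)-4-bromo-2-methoxybenzene | COc1cc(Br)ccc1OCc1ccccc1 | starting material
14 | [4-(benzyloxy)-3-methoxyphenyl]magnesium bromide | COc1cc([Mg]Br)ccc1OCc1ccccc1 | intermediate
15 | [4-(benzyloxy)-3-methoxyphenyl]{4-[4-(benzyloxy)-3-methoxyphenyl]-5,6,8-trimethoxy-3-methylnaphthalen-2-yl}methanol (racemic) | OC(c1ccc(OCc2ccccc2)c(OC)c1)c1cc2c(OC)cc(OC)c(OC)c2c(-c3ccc(OCc4ccccc4)c(OC)c3)c1C | intermediate
16 | 6-[4-(benzyloxy)-3-methoxybenzyl]-8-[4-(benzyloxy)-3-methoxyphenyl]-1,2,4-trimethoxy-7-methylnaphthalene | Cc1c(Cc2ccc(OCc3ccccc3)c(OC)c2)cc2c(OC)cc(OC)c(OC)c2c1-c1ccc(OCc2ccccc2)c(OC)c1 | intermediate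
17 | 6-(4-hydroxy-3-methoxybenzyl)-8-(4-hydroxy-3-methoxyphenyl)-1,2,4-trimethoxy-7-methylnaphthalene | Cc1c(Cc2ccc(O)c(OC)c2)cc2c(OC)cc(OC)c(OC)c2c1-c1ccc(O)c(OC)c1 | intermediate
18 | 6-[4-(acetyloxy)-3-methoxybenzyl]-8-[4-(acetyloxy)-3-methoxyphenyl]-1,2,4-trimethoxy-7-methylnaphthalene | Cc1c(Cc2ccc(OC(C)=O)c(OC)c2)cc2c(OC)cc(OC)c(OC)c2c1-c1ccc(OC(C)=O)c(OC)c1 | intermediate
19 | 6-[4-(acetyloxy)-3-methoxybenzyl]-8-[4-(acetyloxy)-3-methoxyphenyl]-2-methoxy-7-methylnaphthalene-1,4-dione | COC1=CC(=O)c2cc(Cc3ccc(OC(C)=O)c(OC)c3)c(C)c(-c3ccc(OC(C)=O)c(OC)c3)c2C1=O | intermediate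
20 | larreantin, 6-(4-hydroxy-3-methoxybenzyl)-8-(4-hydroxy-3-methoxyphenyl)-2-methoxy-7-methylnaphthalene-1,4-dione (achiral) | COC1=CC(=O)c2cc(Cc3ccc(O)c(OC)c3)c(C)c(-c3ccc(O)c(OC)c3)c2C1=O | target

## Summary

Total step count: 13. Longest linear sequence: 13 steps (1 → 20); 2, 9 and 13 enter as purchased side inputs.

Three steps most likely to fail:

**Step 1 (Stobbe condensation with the unsymmetrical succinate; risk of regio- or double-bond isomers and modest yield).** The fallback sets out from aldehyde 1 and returns at acid 4. The sodium salt of trimethyl phosphonoacetate (NaH, THF/DMF) is alkylated with tert-butyl 2-bromopropanoate to give 4-tert-butyl 1-methyl 2-(dimethoxyphosphoryl)-3-methylbutanedioate F1. Its anion (NaH, THF, 0 °C to rt) olefinates 1 in a Horner–Wadsworth–Emmons reaction to 4-tert-butyl 1-methyl (E)-3-methyl-2-(2,4,5-trimethoxybenzylidene)butanedioate F2, in which the reagent fixes the position of both the double bond and the methyl group. TFA in CH2Cl2 then cleaves only the tert-butyl ester and delivers 4.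

**Step 5 (Suzuki coupling at a triflate flanked by a methyl group and a peri-methoxy group).** The fallback sets out from triflate 8 and returns at biaryl ester 10. Grignard reagent 14 (made from 13 as in step 8) is transmetalated with ZnCl2 in THF to [4-(benzyloxy)-3-methoxyphenyl]zinc chloride F3. This is joined to 8 by Negishi coupling (Pd(OAc)2, XPhos, THF, 60 °C); the arylzinc transmetalates without base or water and tolerates the methyl ester, giving 10.

**Step 12 (oxidative demethylation; risk of the ortho-quinone regioisomer and of material loss on separation).** The fallback sets out from diacetate 18 and returns at target 20. Compound 18 is oxidised with (NH4)2Ce(NO3)6 as before, but the crude mixture of 19 and its isomer 6-[4-(acetyloxy)-3-methoxybenzyl]-8-[4-(acetyloxy)-3-methoxyphenyl]-4-methoxy-7-methylnaphthalene-1,2-dione F4 is not separated. It is hydrolysed with dilute NaOH in aqueous THF under argon and then acidified. Both methoxyquinones give the same vinylogous acid, and the acetates are cleaved too, so the product is 2-hydroxy-6-(4-hydroxy-3-methoxybenzyl)-8-(4-hydroxy-3-methoxyphenyl)-7-methylnaphthalene-1,4-dione F5. Heating F5 in methanolic HCl etherifies only the quinone hydroxyl (Fischer-type etherification, as for lawsone) and gives 20 directly.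

## Further compounds

F1 | step 1 | 4-tert-butyl 1-methyl 2-(dimethoxyphosphoryl)-3-methylbutanedioate | COC(=O)C(P(=O)(OC)OC)C(C)C(=O)OC(C)(C)C
F2 | step 1 | 4-tert-butyl 1-methyl (E)-3-methyl-2-(2,4,5-trimethoxybenzylidene)butanedioate | COC(=O)/C(C(C)C(=O)OC(C)(C)C)=C/c1cc(OC)c(OC)cc1OC
F3 | step 5 | [4-(benzyloxy)-3-methoxyphenyl]zinc chloride | COc1cc([Zn]Cl)ccc1OCc1ccccc1
F4 | step 12 | 6-[4-(acetyloxy)-3-methoxybenzyl]-8-[4-(acetyloxy)-3-methoxyphenyl]-4-methoxy-7-methylnaphthalene-1,2-dione | COC1=CC(=O)C(=O)c2c(-c3ccc(OC(C)=O)c(OC)c3)c(C)c(Cc3ccc(OC(C)=O)c(OC)c3)cc12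
F5 | step 12 | 2-hydroxy-6-(4-hydroxy-3-methoxybenzyl)-8-(4-hydroxy-3-methoxyphenyl)-7-methylnaphthalene-1,4-dione | OC1=CC(=O)c2cc(Cc3ccc(O)c(OC)c3)c(C)c(-c3ccc(O)c(OC)c3)c2C1=O
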